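The 2,3-dihydrofuran ring (O1–C2–C3–C3a–C7a) is read as the Cloke–Wilson isomer of a donor–acceptor spirocyclopropane. C2 carries the electron-rich catechol aryl (donor), and C3a/C7a–O1 is the enol ether of a pyran-2,4-dione (acceptor). The precursor is therefore a 5-oxaspiro[2.5]oct-6-ene-4,8-dione whose three-membered ring (C3a, C3, C2) bears aryl and formyl groups trans, made enantioselectively by an aminocatalytic Michael/alkylation cascade. Lewis-acid ring expansion breaks C3a–C2, forms O1–C2, keeps C3 and sets C2 trans to it. The formyl group is then grown into the second 4-hydroxy-2-pyranone.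

Key step: step 7

Remark: TBS = tert-butyldimethylsilyl; C2, C3, C3a, C7a and O1 are the furo[3,2-c]pyran locants of the target, which is read from its SMILES as the (2S,3S)-trans isomer.
Assumption: the spiro carbon of 10 and the carbinol carbons of 7 and 14 are expected as epimer mixtures and are left undefined in the SMILES, because each becomes sp2 in the following step.

Step 1
Reactants: 1 3,4-dihydroxybenzaldehyde
Product: 2 3,4-bis(TBS-oxy)benzaldehyde
Conditions: TBSCl (2.4 equiv), imidazole (5 equiv), DMF, 0 °C to rt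
Reagents that add atoms: tert-butyldimethylsilyl chloride, CC(C)(C)[Si](C)(C)Cl
Why: Imidazole-promoted O-silylation of both phenols gives a catechol protection that survives amide bases, mild Lewis acids and heat and is removed by fluoride at the end.

Step 2
Reactants: 2 3,4-bis(TBS-oxy)benzaldehyde; 3 2-(triphenylphosphoranylidene)acetaldehyde
Product: 4 (E)-3-[3,4-bis(TBS-oxy)phenyl]prop-2-enal
Conditions: 3 (1.1 equiv), PhMe, 80 °C
Reagents that add atoms: none
Why: Wittig olefination with the stabilised formylmethylene ylide should give the (E)-enal, and the small excess of ylide limits a second homologation.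

Step 3
Reactants: 5 4-hydroxy-6-methyl-2H-pyran-2-one; 6 4-(TBS-oxy)benzaldehyde
Product: 7 4-hydroxy-6-{2-hydroxy-2-[4-(TBS-oxy)phenyl]ethyl}-2H-pyran-2-one (racemic carbinol)
Conditions: LDA (2.3 equiv), THF, −78 °C; then 6, −78 to −40 °C; AcOH quench
Reagents that add atoms: none
Why: The O,C-dianion of the pyranone carries its most reactive carbanion on the 6-methyl carbon, which adds to the aldehyde in an aldol addition; the carbinol centre is removed in step 4.

Step 4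
Reactants: 7 4-hydroxy-6-{2-hydroxy-2-[4-(TBS-oxy)phenyl]ethyl}-2H-pyran-2-one
Product: 8 4-hydroxy-6-{(E)-2-[4-(TBS-oxy)phenyl]ethenyl}-2H-pyran-2-one
Conditions: TsOH·H2O (10 mol %), PhMe, 4 Å MS, 80 °C
Reagents that add atoms: none
Why: Acid-catalysed E1 dehydration through the para-silyloxybenzylic cation should give the conjugated (E)-styrylpyranone.

Step 5
Reactants: 8 4-hydroxy-6-{(E)-2-[4-(TBS-oxy)phenyl]ethenyl}-2H-pyran-2-one
Product: 9 3-bromo-4-hydroxy-6-{(E)-2-[4-(TBS-oxy)phenyl]ethenyl}-2H-pyran-2-one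
Conditions: NBS (1.0 equiv), CH2Cl2, 0 °C, dark
Reagents that add atoms: N-bromosuccinimide, O=C1CCC(=O)N1Br
Why: Electrophilic bromination at C3, the enol carbon of the cyclic 1,3-dicarbonyl, should be much faster than attack on the styryl double bond or the arene.

Step 6
Reactants: 4 (E)-3-[3,4-bis(TBS-oxy)phenyl]prop-2-enal; 9 3-bromo-4-hydroxy-6-{(E)-2-[4-(TBS-oxy)phenyl]ethenyl}-2H-pyran-2-one
Product: 10 (1R,2S)-2-[3,4-bis(TBS-oxy)phenyl]-4,8-dioxo-6-{(E)-2-[4-(TBS-oxy)phenyl]ethenyl}-5-oxaspiro[2.5]oct-6-ene-1-carbaldehyde (aryl and formyl trans; spiro carbon as either epimer)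
Conditions: (S)-α,α-diphenylprolinol trimethylsilyl ether (20 mol %), 2,6-lutidine (1.2 equiv), CH2Cl2, 0 °C; rapid filtration through silica
Reagents that add atoms: none
Why: In this aminocatalytic Michael-initiated ring closure the bromo-enolate carbon of 9 should add to the β-carbon of the iminium ion of 4 on the face not shielded by the diphenyl(silyloxy)methyl group, and the enamine so formed displaces bromide (3-exo-tet) to close the cyclopropane with aryl and formyl trans, which sets C1 and C2 (expected 1R,2S by the usual shielding model).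

Step 7
Reactants: 10 (1R,2S)-2-[3,4-bis(TBS-oxy)phenyl]-4,8-dioxo-6-{(E)-2-[4-(TBS-oxy)phenyl]ethenyl}-5-oxaspiro[2.5]oct-6-ene-1-carbaldehyde
Product: 11 (2S,3S)-2-[3,4-bis(TBS-oxy)phenyl]-4-oxo-6-{(E)-2-[4-(TBS-oxy)phenyl]ethenyl}-2,3-dihydro-4H-furo[3,2-c]pyran-3-carbaldehyde
Conditions: Sc(OTf)3 (5 mol %), CH2Cl2, 0 °C
Reagents that add atoms: none
Why: In this Lewis-acid-catalysed Cloke–Wilson rearrangement, Sc(III) bound to the dione should ionise the donor–acceptor bond C3a–C2 to a benzylic cation stabilised by the para-silyloxy aryl ring and a pyran-2,4-dionate, whose former ketone oxygen then closes on the cation. The closest known reaction is the acid-catalysed ring-opening cyclisation of 1-aryl spiro[2.5]octane-4,8-diones to 2-aryl tetrahydrobenzofuranones. The dihydrofuran closes as a five-membered O-alkylation of the enolate; because the broken bond ends up inside the new ring, the event is a stepwise formal 1,3-shift of C2 from carbon to oxygen and not a concerted displacement. C3 is not touched and keeps the configuration set by the organocatalyst, while the new centre C2 is placed trans to the C3 formyl group by substrate control in the closure and, since O1–C2 ionisation is reversible, by thermodynamic control. The step needs bond selectivity, secured because only the bond between the diacyl carbon and the aryl-bearing carbon is both donor- and doubly acceptor-activated, and O-regioselectivity between ketone and lactone carbonyl oxygen, secured under reversible conditions by the greater stability of the 4-alkoxy-2-pyranone over the 2-alkoxy-4-pyranone.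

Step 8
Reactants: 12 2,2,6-trimethyl-4H-1,3-dioxin-4-one
Product: 13 [(2,2-dimethyl-6-methylidene-6H-1,3-dioxin-4-yl)oxy]trimethylsilane
Conditions: LDA (1.1 equiv), THF, −78 °C; TMSCl (1.2 equiv)
Reagents that add atoms: chlorotrimethylsilane, C[Si](C)(C)Cl
Why: γ-Deprotonation of the vinylogous ester and O-silylation of the lithium dienolate should give the cross-conjugated silyl dienol ether.

Step 9
Reactants: 11 (2S,3S)-2-[3,4-bis(TBS-oxy)phenyl]-4-oxo-6-{(E)-2-[4-(TBS-oxy)phenyl]ethenyl}-2,3-dihydro-4H-furo[3,2-c]pyran-3-carbaldehyde; 13 [(2,2-dimethyl-6-methylidene-6H-1,3-dioxin-4-yl)oxy]trimethylsilane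
Product: 14 6-{2-hydroxy-2-[(2S,3R)-2-[3,4-bis(TBS-oxy)phenyl]-4-oxo-6-{(E)-2-[4-(TBS-oxy)phenyl]ethenyl}-2,3-dihydro-4H-furo[3,2-c]pyran-3-yl]ethyl}-2,2-dimethyl-4H-1,3-dioxin-4-one (carbinol epimers; same spatial arrangement at C2/C3 as 11, the 3R descriptor follows only from CIP priorities)
Conditions: 13 (1.5 equiv), BF3·OEt2 (1.1 equiv), CH2Cl2, −78 °C; aq. NaHCO3
Reagents that add atoms: none
Why: In this vinylogous Mukaiyama aldol the γ-carbon of the dienol ether should attack the BF3-activated aldehyde under non-basic conditions, so the C3–H (α to the formyl group and β to the O1 leaving group) is not enolised; the new carbinol centre is erased in step 10.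

Step 10
Reactants: 14 6-{2-hydroxy-2-[(2S,3R)-dihydrofuropyranon-3-yl]ethyl}-2,2-dimethyl-4H-1,3-dioxin-4-one
Product: 15 2,2-dimethyl-6-{2-oxo-2-[(2S,3S)-2-[3,4-bis(TBS-oxy)phenyl]-4-oxo-6-{(E)-2-[4-(TBS-oxy)phenyl]ethenyl}-2,3-dihydro-4H-furo[3,2-c]pyran-3-yl]ethyl}-4H-1,3-dioxin-4-one
Conditions: Dess–Martin periodinane (1.3 equiv), CH2Cl2, 0 °C to rt
Reagents that add atoms: none
Why: Dess–Martin oxidation of the secondary alcohol is non-basic, and the resulting β-keto dioxinone enolises towards its CH2 group, which should leave C3–H untouched.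

Step 11
Reactants: 15 2,2-dimethyl-6-{2-oxo-2-[(2S,3S)-dihydrofuropyranon-3-yl]ethyl}-4H-1,3-dioxin-4-one
Product: 17 (2S,3S)-2-[3,4-bis(TBS-oxy)phenyl]-3-(4-hydroxy-2-oxo-2H-pyran-6-yl)-6-{(E)-2-[4-(TBS-oxy)phenyl]ethenyl}-2,3-dihydro-4H-furo[3,2-c]pyran-4-one, via acylketene 16 (not isolated)
Conditions: PhMe (0.01 M), 110 °C
Reagents that add atoms: none
Why: Thermal retro-[4+2] of the dioxinone releases acetone and acylketene 16, whose ketone enol adds to the ketene (six-membered O-acylation) and tautomerises to the 4-hydroxy-2-pyranone under neutral conditions that should not touch C2 or C3.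

Step 12
Reactants: 17 (2S,3S)-tris-TBS ether of the target
Product: 18 (2S,3S)-2-(3,4-dihydroxyphenyl)-3-(4-hydroxy-2-oxo-2H-pyran-6-yl)-6-[(E)-2-(4-hydroxyphenyl)ethenyl]-2,3-dihydro-4H-furo[3,2-c]pyran-4-one (CNP0330607.1)
Conditions: HF·pyridine, THF/pyridine, 0 °C to rt
Reagents that add atoms: none
Why: Fluoride should cleave the three aryl silyl ethers while the acidic medium keeps the phenols protonated, which prevents quinone-methide opening of the O1–C2 bond and epimerisation at C3.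

Compound list
1 | 3,4-dihydroxybenzaldehyde | O=Cc1ccc(O)c(O)c1 | starting material
2 | 3,4-bis(TBS-oxy)benzaldehyde | O=Cc1ccc(O[Si](C)(C)C(C)(C)C)c(O[Si](C)(C)C(C)(C)C)c1 | intermediate
3 | 2-(triphenylphosphoranylidene)acetaldehyde | O=CC=P(c1ccccc1)(c1ccccc1)c1ccccc1 | starting material
4 | (E)-3-[3,4-bis(TBS-oxy)phenyl]prop-2-enal | O=C/C=C/c1ccc(O[Si](C)(C)C(C)(C)C)c(O[Si](C)(C)C(C)(C)C)c1 | intermediate
5 | 4-hydroxy-6-methyl-2H-pyran-2-one | Cc1cc(O)cc(=O)o1 | starting material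
6 | 4-(TBS-oxy)benzaldehyde | O=Cc1ccc(O[Si](C)(C)C(C)(C)C)cc1 | starting material
7 | 4-hydroxy-6-{2-hydroxy-2-[4-(TBS-oxy)phenyl]ethyl}-2H-pyran-2-one (racemic) | O=c1cc(O)cc(CC(O)c2ccc(O[Si](C)(C)C(C)(C)C)cc2)o1 | intermediate
8 | 4-hydroxy-6-{(E)-2-[4-(TBS-oxy)phenyl]ethenyl}-2H-pyran-2-one | O=c1cc(O)cc(/C=C/c2ccc(O[Si](C)(C)C(C)(C)C)cc2)o1 | intermediate
9 | 3-bromo-4-hydroxy-6-{(E)-2-[4-(TBS-oxy)phenyl]ethenyl}-2H-pyran-2-one | O=c1oc(/C=C/c2ccc(O[Si](C)(C)C(C)(C)C)cc2)cc(O)c1Br | intermediate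
10 | (1R,2S)-2-[3,4-bis(TBS-oxy)phenyl]-4,8-dioxo-6-{(E)-2-[4-(TBS-oxy)phenyl]ethenyl}-5-oxaspiro[2.5]oct-6-ene-1-carbaldehyde (trans; spiro carbon undefined) | O=C[C@@H]1[C@@H](c2ccc(O[Si](C)(C)C(C)(C)C)c(O[Si](C)(C)C(C)(C)C)c2)C13C(=O)OC(/C=C/c2ccc(O[Si](C)(C)C(C)(C)C)cc2)=CC3=O | intermediate
11 | (2S,3S)-2-[3,4-bis(TBS-oxy)phenyl]-4-oxo-6-{(E)-2-[4-(TBS-oxy)phenyl]ethenyl}-2,3-dihydro-4H-furo[3,2-c]pyran-3-carbaldehyde | O=C[C@H]2c3c(cc(/C=C/c4ccc(O[Si](C)(C)C(C)(C)C)cc4)oc3=O)O[C@@H]2c2ccc(O[Si](C)(C)C(C)(C)C)c(O[Si](C)(C)C(C)(C)C)c2 | intermediate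
12 | 2,2,6-trimethyl-4H-1,3-dioxin-4-one | CC1=CC(=O)OC(C)(C)O1 | starting material
13 | [(2,2-dimethyl-6-methylidene-6H-1,3-dioxin-4-yl)oxy]trimethylsilane | C=C1C=C(O[Si](C)(C)C)OC(C)(C)O1 | intermediate
14 | 6-{2-hydroxy-2-[(2S,3R)-2-[3,4-bis(TBS-oxy)phenyl]-4-oxo-6-{(E)-2-[4-(TBS-oxy)phenyl]ethenyl}-2,3-dihydro-4H-furo[3,2-c]pyran-3-yl]ethyl}-2,2-dimethyl-4H-1,3-dioxin-4-one (carbinol undefined) | CC1(C)OC(CC(O)[C@H]2c3c(cc(/C=C/c4ccc(O[Si](C)(C)C(C)(C)C)cc4)oc3=O)O[C@@H]2c2ccc(O[Si](C)(C)C(C)(C)C)c(O[Si](C)(C)C(C)(C)C)c2)=CC(=O)O1 | intermediate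
15 | 2,2-dimethyl-6-{2-oxo-2-[(2S,3S)-2-[3,4-bis(TBS-oxy)phenyl]-4-oxo-6-{(E)-2-[4-(TBS-oxy)phenyl]ethenyl}-2,3-dihydro-4H-furo[3,2-c]pyran-3-yl]ethyl}-4H-1,3-dioxin-4-one | CC1(C)OC(CC(=O)[C@H]2c3c(cc(/C=C/c4ccc(O[Si](C)(C)C(C)(C)C)cc4)oc3=O)O[C@@H]2c2ccc(O[Si](C)(C)C(C)(C)C)c(O[Si](C)(C)C(C)(C)C)c2)=CC(=O)O1 | intermediate
16 | 5-[(2S,3S)-2-[3,4-bis(TBS-oxy)phenyl]-4-oxo-6-{(E)-2-[4-(TBS-oxy)phenyl]ethenyl}-2,3-dihydro-4H-furo[3,2-c]pyran-3-yl]-3,5-dioxopent-1-en-1-one (acylketene, not isolated) | O=C=CC(=O)CC(=O)[C@H]2c3c(cc(/C=C/c4ccc(O[Si](C)(C)C(C)(C)C)cc4)oc3=O)O[C@@H]2c2ccc(O[Si](C)(C)C(C)(C)C)c(O[Si](C)(C)C(C)(C)C)c2 | intermediate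
17 | (2S,3S)-2-[3,4-bis(TBS-oxy)phenyl]-3-(4-hydroxy-2-oxo-2H-pyran-6-yl)-6-{(E)-2-[4-(TBS-oxy)phenyl]ethenyl}-2,3-dihydro-4H-furo[3,2-c]pyran-4-one | O=c1cc(O)cc([C@H]2c3c(cc(/C=C/c4ccc(O[Si](C)(C)C(C)(C)C)cc4)oc3=O)O[C@@H]2c2ccc(O[Si](C)(C)C(C)(C)C)c(O[Si](C)(C)C(C)(C)C)c2)o1 | intermediate
18 | (2S,3S)-2-(3,4-dihydroxyphenyl)-3-(4-hydroxy-2-oxo-2H-pyran-6-yl)-6-[(E)-2-(4-hydroxyphenyl)ethenyl]-2,3-dihydro-4H-furo[3,2-c]pyran-4-one | O=c1cc(O)cc([C@H]2c3c(cc(/C=C/c4ccc(O)cc4)oc3=O)O[C@@H]2c2ccc(O)c(O)c2)o1 | target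

Total step count: 12.
Longest linear sequence: 9 steps (steps 3, 4, 5, 6, 7, 9, 10, 11, 12, from 5 and 6 to 18).

Steps most likely to fail

Step 6. The hindered bromo-enolate of 9 may add too slowly to the iminium ion, the amine catalyst may be consumed by alkylation or acylation by the spiro-activated product, or the formylcyclopropane may fragment by enamine-driven ring opening with loss of enantiopurity. The fallback sets out from 4 and 8 and builds the ring in separate operations. Iminium-catalysed Michael addition of the unbrominated pyranone 8 to 4 (same prolinol silyl ether, benzoic acid, CH2Cl2) should give the lactol (4S)-4-[3,4-bis(TBS-oxy)phenyl]-2-hydroxy-7-{(E)-2-[4-(TBS-oxy)phenyl]ethenyl}-3,4-dihydro-2H,5H-pyrano[4,3-b]pyran-5-one F1. NBS in CH2Cl2 at −20 °C should brominate its enol ether carbon with opening of the lactol to the bromo-dione aldehyde 3-bromo-3-[(1S)-1-[3,4-bis(TBS-oxy)phenyl]-3-oxopropyl]-6-{(E)-2-[4-(TBS-oxy)phenyl]ethenyl}-2H-pyran-2,4(3H)-dione F2. The prolinol catalyst with 2,6-lutidine should then close the three-membered ring by intramolecular enamine alkylation (trans), which comes back to the route at 10.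

Step 7. The product aldehyde may enolise under Lewis acid and expel the pyranone oxygen (erosion of C3), and closure through the lactone carbonyl oxygen may compete. The fallback sets out from 10 and postpones the ring expansion until the formyl group has been consumed. A TMSOTf-catalysed vinylogous Mukaiyama aldol of 10 with 13 (CH2Cl2, −78 °C) should give the O-trimethylsilyl aldol 6-{2-[(1R,2S)-2-[3,4-bis(TBS-oxy)phenyl]-4,8-dioxo-6-{(E)-2-[4-(TBS-oxy)phenyl]ethenyl}-5-oxaspiro[2.5]oct-6-en-1-yl]-2-(trimethylsilyloxy)ethyl}-2,2-dimethyl-4H-1,3-dioxin-4-one F3, in which no free hydroxyl is exposed next to the acylating spiro-lactone. Sc(OTf)3 at 0 °C should then expand the cyclopropane of F3 to the O-trimethylsilyl ether of 14, F4. Citric acid in MeOH removes the trimethylsilyl group and comes back to the route at 14.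

Step 9. BF3 may ionise the benzylic O1–C2 bond so that the cation alkylates the dienol ether, or the hindered aldehyde may not react. The fallback sets out from 11 and changes both the nucleophile and the way the pyranone is closed. Commercial 1-methoxy-1,3-bis(trimethylsilyloxy)buta-1,3-diene with catalytic Ti(OiPr)4/BINOL (THF, −78 to 0 °C, acidic work-up) should give methyl 5-hydroxy-3-oxo-5-[(2S,3R)-2-[3,4-bis(TBS-oxy)phenyl]-4-oxo-6-{(E)-2-[4-(TBS-oxy)phenyl]ethenyl}-2,3-dihydro-4H-furo[3,2-c]pyran-3-yl]pentanoate F5. Dess–Martin oxidation should give the corresponding methyl 3,5-dioxopentanoate F6. DBU in PhMe at rt should lactonise its enolate with loss of methanol, which comes back to the route at 17.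

Further compounds
F1 | step 6 | (4S)-4-[3,4-bis(TBS-oxy)phenyl]-2-hydroxy-7-{(E)-2-[4-(TBS-oxy)phenyl]ethenyl}-3,4-dihydro-2H,5H-pyrano[4,3-b]pyran-5-one (anomers) | OC1C[C@@H](c2ccc(O[Si](C)(C)C(C)(C)C)c(O[Si](C)(C)C(C)(C)C)c2)c2c(O1)cc(/C=C/c1ccc(O[Si](C)(C)C(C)(C)C)cc1)oc2=O
F2 | step 6 | 3-bromo-3-[(1S)-1-[3,4-bis(TBS-oxy)phenyl]-3-oxopropyl]-6-{(E)-2-[4-(TBS-oxy)phenyl]ethenyl}-2H-pyran-2,4(3H)-dione | O=CC[C@@H](c1ccc(O[Si](C)(C)C(C)(C)C)c(O[Si](C)(C)C(C)(C)C)c1)C1(Br)C(=O)OC(/C=C/c2ccc(O[Si](C)(C)C(C)(C)C)cc2)=CC1=O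
F3 | step 7 | 6-{2-[(1R,2S)-2-[3,4-bis(TBS-oxy)phenyl]-4,8-dioxo-6-{(E)-2-[4-(TBS-oxy)phenyl]ethenyl}-5-oxaspiro[2.5]oct-6-en-1-yl]-2-(trimethylsilyloxy)ethyl}-2,2-dimethyl-4H-1,3-dioxin-4-one | CC1(C)OC(CC(O[Si](C)(C)C)[C@@H]2[C@@H](c3ccc(O[Si](C)(C)C(C)(C)C)c(O[Si](C)(C)C(C)(C)C)c3)C24C(=O)OC(/C=C/c3ccc(O[Si](C)(C)C(C)(C)C)cc3)=CC4=O)=CC(=O)O1
F4 | step 7 | O-trimethylsilyl ether of 14 | CC1(C)OC(CC(O[Si](C)(C)C)[C@H]2c3c(cc(/C=C/c4ccc(O[Si](C)(C)C(C)(C)C)cc4)oc3=O)O[C@@H]2c2ccc(O[Si](C)(C)C(C)(C)C)c(O[Si](C)(C)C(C)(C)C)c2)=CC(=O)O1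
F5 | step 9 | methyl 5-hydroxy-3-oxo-5-[(2S,3R)-2-[3,4-bis(TBS-oxy)phenyl]-4-oxo-6-{(E)-2-[4-(TBS-oxy)phenyl]ethenyl}-2,3-dihydro-4H-furo[3,2-c]pyran-3-yl]pentanoate | COC(=O)CC(=O)CC(O)[C@H]2c3c(cc(/C=C/c4ccc(O[Si](C)(C)C(C)(C)C)cc4)oc3=O)O[C@@H]2c2ccc(O[Si](C)(C)C(C)(C)C)c(O[Si](C)(C)C(C)(C)C)c2
F6 | step 9 | methyl 3,5-dioxo-5-[(2S,3S)-2-[3,4-bis(TBS-oxy)phenyl]-4-oxo-6-{(E)-2-[4-(TBS-oxy)phenyl]ethenyl}-2,3-dihydro-4H-furo[3,2-c]pyran-3-yl]pentanoate | COC(=O)CC(=O)CC(=O)[C@H]2c3c(cc(/C=C/c4ccc(O[Si](C)(C)C(C)(C)C)cc4)oc3=O)O[C@@H]2c2ccc(O[Si](C)(C)C(C)(C)C)c(O[Si](C)(C)C(C)(C)C)c2
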